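The side chain is cut at two bonds at once: the ester bond between O4 of the pyranone and the acyl carbon, and the CH2–CMe2(O) bond. A photochemical Wolff rearrangement of a siloxy diazoketone releases a small, neutral ketene beside the hydroxypyranone, so one operation builds the 3-oxygenated 3-methylbutanoyl chain and attaches it. The step exploits the acidic enolic O–H on C4 of the 2-pyranone ring, crowded by the quaternary carbon attached to C3, which adds to the sp carbon of the ketene without base. The precursors are 4-hydroxy-3-(2-methylbut-3-en-2-yl)-6-phenyl-2-pyranone and 1-diazo-3-methyl-3-(triethylsilyloxy)butan-2-one.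

Key step: step 7

Assumption: the target is achiral, so no step sets or protects a stereocentre; 3-hydroxy-3-methylbutan-2-one is taken as a commercial starting material; ring atoms are numbered O1, C2 (lactone C=O), C3, C4, C5, C6 (phenyl-bearing).

Step 1
Reactants: 1 ethyl acetoacetate; 2 methyl benzoate
Product: 3 ethyl 3,5-dioxo-5-phenylpentanoate
Conditions: NaH, THF, 0 °C; n-BuLi, 0 °C; then 2 (0.5 equiv), 0 °C → rt; aq. HCl
Reagents that add atoms: none
Why: Crossed Claisen condensation of the acetoacetate dianion (Huckin–Weiler conditions), in which the more basic terminal carbanion attacks the non-enolisable ester and the excess dianion absorbs the acidic proton of the triketone product.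

Step 2
Reactants: 3 ethyl 3,5-dioxo-5-phenylpentanoate
Product: 4 4-hydroxy-6-phenyl-2H-pyran-2-one
Conditions: DBU, PhMe, reflux; aq. HCl
Reagents that add atoms: none
Why: Base-promoted lactonisation, in which the enol oxygen of the benzoyl ketone attacks the ethyl ester (6-exo-trig acyl substitution) and loss of ethanol gives the stable 4-hydroxy-2-pyranone, the standard closure of 3,5-diketo esters.

Step 3
Reactants: 4 4-hydroxy-6-phenyl-2H-pyran-2-one; 5 prenol (3-methylbut-2-en-1-ol)
Product: 6 4-(3-methylbut-2-enyloxy)-6-phenyl-2H-pyran-2-one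
Conditions: PPh3, DIAD, THF, 0 °C → rt
Reagents that add atoms: none
Why: Mitsunobu etherification, for which the acidic enol (pKa about 5) is a good pronucleophile and which is known to alkylate 4-hydroxy-2-pyranones at O4 with primary allylic alcohols, avoiding the C3-alkylation that pyronate salts tend to give with prenyl halides.

Step 4
Reactants: 6 4-(3-methylbut-2-enyloxy)-6-phenyl-2H-pyran-2-one
Product: 7 4-hydroxy-3-(2-methylbut-3-en-2-yl)-6-phenyl-2H-pyran-2-one
Conditions: PhMe, 110 °C, Ar, sealed tube
Reagents that add atoms: none
Why: Thermal Claisen rearrangement of the allyl vinyl ether unit C3=C4–O–CH2–CH=CMe2 should deliver the inverted 1,1-dimethylallyl group to C3, the only carbon joined to C4 by a C=C bond, and re-enolisation restores the 4-hydroxypyranone, while the moderate temperature and neutral medium hold back further cyclisation of the product.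

Step 5
Reactants: 8 3-hydroxy-3-methylbutan-2-one
Product: 9 3-methyl-3-(triethylsilyloxy)butan-2-one
Conditions: TESOTf, 2,6-lutidine, CH2Cl2, −78 → 0 °C
Reagents that add atoms: triethylsilyl trifluoromethanesulfonate, CC[Si](CC)(CC)OS(=O)(=O)C(F)(F)F
Why: Silylation of a hindered tertiary alcohol with a silyl triflate and a weak, non-nucleophilic pyridine base, which should not enolise the methyl ketone at low temperature.

Step 6
Reactants: 9 3-methyl-3-(triethylsilyloxy)butan-2-one
Product: 11 1-diazo-3-methyl-3-(triethylsilyloxy)butan-2-one, via trifluoroacetyl diketone 10 (not isolated)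
Conditions: LiN(SiMe3)2, THF, −78 °C; CF3CO2CH2CF3; cold 5% aq. HCl work-up; then 4-acetamidobenzenesulfonyl azide, Et3N, H2O (1 equiv), MeCN, rt
Reagents that add atoms: 4-acetamidobenzenesulfonyl azide, CC(=O)Nc1ccc(cc1)S(=O)(=O)N=[N+]=[N-]
Why: Detrifluoroacetylative diazo transfer (Danheiser procedure), in which the enolate of the only enolisable position is trifluoroacetylated and the crude activated diketone takes up the diazo group from the sulfonyl azide with loss of the trifluoroacetyl group as the N-acyl sulfonamide, under conditions a tertiary silyl ether tolerates.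

Step 7
Reactants: 7 4-hydroxy-3-(2-methylbut-3-en-2-yl)-6-phenyl-2H-pyran-2-one; 11 1-diazo-3-methyl-3-(triethylsilyloxy)butan-2-one
Product: 13 3-(2-methylbut-3-en-2-yl)-2-oxo-6-phenyl-2H-pyran-4-yl 3-methyl-3-(triethylsilyloxy)butanoate, via siloxy ketene 12 (not isolated)
Conditions: 11 (1.5 equiv, added in portions), blue LEDs (ca. 450 nm), CH2Cl2, 0 °C, Ar
Reagents that add atoms: none
Why: Excitation in the weak long-wavelength band of the s-cis diazoketone, beyond the absorption edge of the phenylpyranone, should expel N2 with concerted 1,2-shift of the siloxy-bearing tertiary carbon to the diazo carbon (new CH–CMe2 bond) to give monosubstituted ketene 12, across whose C=C bond the enolic O4–H of 7 then adds (new O4–acyl bond). The closest known chemistry is the photochemical Wolff step of the Arndt–Eistert homologation with capture of the ketene by an acidic O–H nucleophile such as a carboxylic acid or phenol, which is also known under visible LED light. No ring is closed and no stereocentre is formed. The step needs acylation at O4 in preference to O2 or C3, and ahead of dark protonation of the diazo carbon and ketene dimerisation. C3 is fully substituted, the 4-acyloxy-2-pyranone is the more stable O-acyl isomer, the sp carbon of the ketene is slim enough to reach the oxygen beside the quaternary centre, and gradual photochemical release of 12 at 0 °C keeps its concentration low. Masking the tertiary hydroxyl as its triethylsilyl ether rules out lactonisation of 12, and the absence of alkoxide or amine base should prevent elimination of pyronate from the product.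

Step 8
Reactants: 13 3-(2-methylbut-3-en-2-yl)-2-oxo-6-phenyl-2H-pyran-4-yl 3-methyl-3-(triethylsilyloxy)butanoate
Product: 14 3-(2-methylbut-3-en-2-yl)-2-oxo-6-phenyl-2H-pyran-4-yl 3-hydroxy-3-methylbutanoate
Conditions: HF·pyridine, pyridine, THF, 0 °C → rt, plastic vessel
Reagents that add atoms: none
Why: Fluoride-driven desilylation under buffered, weakly acidic conditions, in which the Si–O bond is cleaved through formation of the strong Si–F bond without alkoxide being generated, so the base-labile enol ester and the tertiary beta-hydroxyl should survive.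

Compound list
1 | ethyl acetoacetate | CCOC(=O)CC(C)=O | starting material
2 | methyl benzoate | COC(=O)c1ccccc1 | starting material
3 | ethyl 3,5-dioxo-5-phenylpentanoate | CCOC(=O)CC(=O)CC(=O)c1ccccc1 | intermediate
4 | 4-hydroxy-6-phenyl-2H-pyran-2-one | O=c1cc(O)cc(-c2ccccc2)o1 | intermediate
5 | prenol (3-methylbut-2-en-1-ol) | CC(C)=CCO | starting material
6 | 4-(3-methylbut-2-enyloxy)-6-phenyl-2H-pyran-2-one | CC(C)=CCOc1cc(-c2ccccc2)oc(=O)c1 | intermediate
7 | 4-hydroxy-3-(2-methylbut-3-en-2-yl)-6-phenyl-2H-pyran-2-one | C=CC(C)(C)c1c(O)cc(-c2ccccc2)oc1=O | intermediate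
8 | 3-hydroxy-3-methylbutan-2-one | CC(=O)C(C)(C)O | starting material
9 | 3-methyl-3-(triethylsilyloxy)butan-2-one | CC(=O)C(C)(C)O[Si](CC)(CC)CC | intermediate
10 | 1,1,1-trifluoro-5-methyl-5-(triethylsilyloxy)hexane-2,4-dione | CC(C)(O[Si](CC)(CC)CC)C(=O)CC(=O)C(F)(F)F | intermediate
11 | 1-diazo-3-methyl-3-(triethylsilyloxy)butan-2-one | CC(C)(O[Si](CC)(CC)CC)C(=O)C=[N+]=[N-] | intermediate
12 | 3-methyl-3-(triethylsilyloxy)but-1-en-1-one | CC(C)(O[Si](CC)(CC)CC)C=C=O | intermediate
13 | 3-(2-methylbut-3-en-2-yl)-2-oxo-6-phenyl-2H-pyran-4-yl 3-methyl-3-(triethylsilyloxy)butanoate | C=CC(C)(C)c1c(OC(=O)CC(C)(C)O[Si](CC)(CC)CC)cc(-c2ccccc2)oc1=O | intermediate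
14 | 3-(2-methylbut-3-en-2-yl)-2-oxo-6-phenyl-2H-pyran-4-yl 3-hydroxy-3-methylbutanoate | C=CC(C)(C)c1c(OC(=O)CC(C)(C)O)cc(-c2ccccc2)oc1=O | target

Total step count: 8. Longest linear sequence: 6 steps (steps 1, 2, 3, 4, 7 and 8).

Steps most likely to fail

Step 7. The hindered enol may add to the ketene too slowly, so that the ketene dimerises or is lost to adventitious water, or the diazoketone may be protonated in the dark before it is photolysed. The fallback sets out from 7 and returns at 13, and forms the ester by conventional acylation with the preformed acid. Commercial 3-hydroxy-3-methylbutanoic acid is bis-silylated (TESCl, imidazole, DMF) to triethylsilyl 3-methyl-3-(triethylsilyloxy)butanoate F1. Its silyl ester is cleaved selectively (K2CO3, MeOH/THF/H2O, 0 °C) to 3-methyl-3-(triethylsilyloxy)butanoic acid F2. Compound 7 is then esterified with F2 by carbodiimide coupling (EDC·HCl, catalytic DMAP, CH2Cl2, 0 °C), which should give 13 because the blocked C3 leaves no site for O-to-C acyl migration.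

Step 4. The rearranged enol may react further at the reaction temperature, by addition of O4–H to the new vinyl group or by abnormal Claisen isomerisation of the 1,1-dimethylallyl group, or the rearrangement may stall. The fallback sets out from 6 and returns at 7, and runs the rearrangement with capture of the enol as it forms. Heating 6 in Ac2O with NaOAc (140 °C) should give 3-(2-methylbut-3-en-2-yl)-2-oxo-6-phenyl-2H-pyran-4-yl acetate F3, in which the hydroxyl can no longer attack the alkene. Brief methanolysis of this activated enol acetate (K2CO3, MeOH, 0 °C) then releases 7.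

Step 8. The hindered tertiary Si–O bond may be cleaved too slowly, so that acyl transfer to pyridine or fluoride, or collapse of the beta-oxygenated ester with loss of pyronate, destroys the ester first. The fallback sets out from 8 and returns at 14, keeping the same disconnection but carrying a silyl group labile enough to fall off under nearly neutral hydrolysis.
- Compound 8 is silylated (TMSCl, imidazole, CH2Cl2) to 3-methyl-3-(trimethylsilyloxy)butan-2-one F4.
- Trifluoroacetylation (LiN(SiMe3)2, CF3CO2CH2CF3, THF, −78 °C; aq. NaH2PO4 work-up) gives crude 1,1,1-trifluoro-5-methyl-5-(trimethylsilyloxy)hexane-2,4-dione F5.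
- Diazo transfer (4-acetamidobenzenesulfonyl azide, Et3N, H2O, MeCN) gives 1-diazo-3-methyl-3-(trimethylsilyloxy)butan-2-one F6.
- Irradiation of F6 with 7 under the conditions of step 7 generates 3-methyl-3-(trimethylsilyloxy)but-1-en-1-one F7, which is captured to give 3-(2-methylbut-3-en-2-yl)-2-oxo-6-phenyl-2H-pyran-4-yl 3-methyl-3-(trimethylsilyloxy)butanoate F8.
- Stirring F8 with dilute aqueous citric acid in THF at 0 °C should remove the trimethylsilyl group and give 14 without fluoride or amine.

Further compounds
F1 | step 7 | triethylsilyl 3-methyl-3-(triethylsilyloxy)butanoate | CC[Si](CC)(CC)OC(=O)CC(C)(C)O[Si](CC)(CC)CC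
F2 | step 7 | 3-methyl-3-(triethylsilyloxy)butanoic acid | CC(C)(CC(=O)O)O[Si](CC)(CC)CC
F3 | step 4 | 3-(2-methylbut-3-en-2-yl)-2-oxo-6-phenyl-2H-pyran-4-yl acetate | C=CC(C)(C)c1c(OC(C)=O)cc(-c2ccccc2)oc1=O
F4 | step 8 | 3-methyl-3-(trimethylsilyloxy)butan-2-one | CC(=O)C(C)(C)O[Si](C)(C)C
F5 | step 8 | 1,1,1-trifluoro-5-methyl-5-(trimethylsilyloxy)hexane-2,4-dione | CC(C)(O[Si](C)(C)C)C(=O)CC(=O)C(F)(F)F
F6 | step 8 | 1-diazo-3-methyl-3-(trimethylsilyloxy)butan-2-one | CC(C)(O[Si](C)(C)C)C(=O)C=[N+]=[N-]
F7 | step 8 | 3-methyl-3-(trimethylsilyloxy)but-1-en-1-one | CC(C)(O[Si](C)(C)C)C=C=O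
F8 | step 8 | 3-(2-methylbut-3-en-2-yl)-2-oxo-6-phenyl-2H-pyran-4-yl 3-methyl-3-(trimethylsilyloxy)butanoate | C=CC(C)(C)c1c(OC(=O)CC(C)(C)O[Si](C)(C)C)cc(-c2ccccc2)oc1=O
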